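## Structural features

The target is one cyclohexene ring (C1–C6, alkene C2=C3) with a single exocyclic carbon, C7, on C3; C1 carries a methyl ether, C4 a free hydroxyl, C5 a benzoate, C6 a free hydroxyl and C7 the second benzoate. The four stereocentres C4, C5, C6 and C1 are contiguous and all R, with O4/O5 cis, O5/O6 trans and O6/O1 cis. The C5 benzoate lies between two free hydroxyls and can migrate to O4 or O6 under base, and the allylic C1–OMe and C4–OH bonds can ionise under acid, after which further eliminations would aromatise the ring. The real difficulty is not the skeleton but that four secondary oxygens of similar reactivity must end as OMe, OH, OBz and OH, the hardest choice being O5 against O4 inside a cis-diol. The key step exploits the fact that C4(OH)–C5(O) is a cis-1,2-diol whose C4 is bonded to the alkene carbon C3: cutting C4–C5 leaves a C4 enal and a C5 aldehyde that the Z C2=C3 bond holds side by side, so one reductive carbonyl–carbonyl coupling can re-form the bond, the ring and both stereocentres. The remaining stereocentres C6 and C1 are an erythro pair that maps onto D-erythronolactone (1), with the lactone carbonyl as C5, the CH2O carbon as C2, the more acidic α-hydroxyl as O6 and the β-hydroxyl as O1. In the cyclisation substrate the two silyl ethers are deliberately different: a tert-butyldimethylsilyl ether at O6, and a bulkier triisopropylsilyl ether at O7 that should resist transfer to the neighbouring C4 alkoxide and shield O4 in the later acylation.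

## Logic of the disconnections

17 ⇒ 16 + 13. The C7–O acyl bond is cut. The primary allylic hydroxyl is the most accessible of the three free hydroxyls of 16, so the easiest ester is placed last. This removes one benzoate and leaves a triol monoester. The forward step must acylate O7 only, without moving the O5 benzoate to O4 or O6, which calls for a weak hindered base and low temperature.

16 ⇒ 15. The O6–Si and O7–Si bonds are cut. Both silyl ethers can fall together because no later step has to tell O6 from O7. The demand is a fluoride source acidic enough to suppress 1,2-acyl migration and mild enough to spare the allylic ether.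

15 ⇒ 12 + 13 (through 14). The C5–O acyl bond is cut. In 12 only the cis pair O4/O5 is free, so the problem shrinks to one regiochemical choice. The forward step must acylate O5 and not O4. The tin acetal 14 is chosen because such acetals of cyclic cis-diols react at the equatorial oxygen, which should be O5 in the preferred half-chair of 12. An orthoester opening would favour the axial oxygen (O4 in that half-chair) and is therefore kept only as a reserve.

12 ⇒ 11. The ring bond C4–C5 is cut. This removes the ring and two stereocentres and leaves an acyclic dialdehyde whose only stereocentres are C1 and C6. The forward step must couple the two carbonyl carbons reductively, in preference to simple reduction, and must place O4 cis to O5 and O5 trans to O6.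

11 ⇒ 10 ⇒ 9. No skeletal bond is cut; oxidation levels are adjusted. The C4 aldehyde comes from the allylic alcohol of 10, and that alcohol together with the C5 aldehyde comes from the ester and the N-methoxy-N-methylamide of 9 in one hydride reduction. The two aldehydes are unveiled as late as possible because 11 can lose its Z geometry or epimerise at C6. The demand is mild, non-basic conditions and immediate use.

9 ⇒ 5 + 8. The C2=C3 double bond is cut. This separates the chiral C5–C6–C1–C2 piece from the achiral C3/C4/C7 piece. The forward olefination must place the ester (the future C4) cis to the C1 chain and must not epimerise the α-methoxy aldehyde 5.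

8 ⇒ 6 + 7. The C3–C7 bond is cut. The oxygenated one-carbon unit is attached to a commercial phosphonoacetate by alkylation. The demand is mono-alkylation at carbon.

5 ⇒ 4 ⇒ 3. The C2 aldehyde is taken back to the primary alcohol of 4, and the amide C–N bond is cut to return the lactone 3. The lactone ring is the device that keeps C5 (carbonyl) and C2 (CH2O) different. The forward aminolysis must open the ring without silyl migration, and the oxidation must leave C1 untouched.

3 ⇒ 2 ⇒ 1. The O1–CH3 and O6–Si bonds are cut. C6 and C1 are taken unchanged from 1, so no stereocentre has to be created before the key step. The demands are silylation at the more acidic α-hydroxyl only, and methylation without alkoxide so that the silyl group does not migrate and the lactone does not eliminate.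

## Other disconnections considered

Alternative 1: The C4–O and C5–O bonds are traced back to an arene, and the carbocycle is never opened. The forward key step is a whole-cell toluene dioxygenase oxidation of bromobenzene A1 to (1S,2S)-3-bromocyclohexa-3,5-diene-1,2-diol A2.
- In favour: A2 already holds O4 and O5 cis and in the correct absolute sense. Acetal protection and osmium-catalysed dihydroxylation of the distal alkene on the face opposite the acetal would add O6 and O1 with the correct relative configuration. The vinyl bromide is a handle for C7.
- Against: O1 and O6 arrive as an undifferentiated cis-diol, of which only O1 may be methylated, and O4/O5 must still be told apart after acetal removal. That is two regiochemical choices on cis-diols where the chosen plan has one. A2 also tends to aromatise and dimerise.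
- Comparison, structure: the alternative is better, since the ring and all four stereocentres come from proven operations.
- Comparison, mechanism: the alternative is better, since it needs no new method.
- Comparison, step economy: about ten operations would be needed, which is equal to or slightly better than the chosen plan.
- The chosen plan is better only in that O1 and O6 are differentiated from the first two steps and that no fermentation is needed.

Alternative 2: The target bonds C3–C4 and C5–C6 are cut together. The forward key step is a Diels–Alder addition of methyl 2-oxo-2H-pyran-3-carboxylate A3 to 2,2-dimethyl-1,3-dioxole A4 under Cu(OTf)2 (divalent copper) with a chiral bis(oxazoline), giving the bridged lactone A5.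
- In favour: one catalytic step would form two C–C bonds, the ring and three stereocentres (C4, C5, C6), and the ester carbon is the future C7. The endo adduct has the acetal oxygens anti to the lactone bridge, which is the required O5/O6 trans relation. On bonds and stereocentres per step, and on precedent for the activation mode, the alternative is better than the chosen key step.
- Against: the lactone carbonyl is an extra carbon on C3 that must be excised. C1 arrives as an unoxygenated alkene carbon, so the methoxy group needs an allylic oxidation with alkene transposition and a new stereocentre. Such bridged lactones lose CO2 readily, and A4 is a volatile, weakly reactive dienophile.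
- Comparison, structure: the chosen plan is better, since every carbon of its cyclisation substrate ends in the target and C1 is oxygenated from the start.
- Comparison, step economy: the work after A5 (carbon excision, C1 oxygenation, ester reduction, the same O4/O5 choice) would probably make the alternative no shorter.
- Comparison, stereocontrol: the alternative's absolute configuration rests on a catalyst, the chosen plan's on the chiral pool.

Alternative 3: The C5–O and C6–O bonds are cut back to a cross-conjugated dienone. The forward key step is a phase-transfer epoxidation of the quinone monoketal A6 with an alkyl hydroperoxide and a cinchona-derived quaternary ammonium salt, giving the epoxy enone A7 at the unsubstituted enone bond.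
- In favour: every ring carbon and C7 come from a cheap aromatic precursor, and the nucleophilic epoxidation should prefer the unsubstituted enone bond. Opening of A7 by benzoate at C5 (α to the ketone) with inversion would give the trans O5/O6 pattern and put the benzoate directly on O5. On this point the alternative is better than the chosen plan, which must select O5 within a cis-diol.
- On step economy it is also better (perhaps eight operations).
- Against: asymmetric induction in this substrate class is uncertain. C4 (ketone reduction) and C1 (ketal to a single methyl ether) would both be set later by substrate control. The β-hydroxy ketone formed on epoxide opening can eliminate and aromatise.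
- Comparison, mechanism: the reaction type is established, so the alternative is equal or better on precedent.
- Comparison, structure: the chosen plan is more secure, since C1 and C6 come fixed from 1 and C4/C5 are set together in one organised step.

Key step: step 9

Remark: locants C1–C7 are those of the target throughout (C1 OMe, C2=C3, C7 on C3, O4/O5/O6 in order); the cyclisation substrate 11 is (4R,5R), which 1 delivers without any inversion; (triisopropylsiloxy)methyl chloride 7 is taken as a commercial reagent.

## Route

Step 1
Reactants: 1 D-erythronolactone
Product: 2 (3R,4R)-3-[(tert-butyldimethylsilyl)oxy]-4-hydroxydihydrofuran-2(3H)-one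
Conditions: TBSCl (1.05 equiv), imidazole, DMF, −20 → 0 °C
Reagents that add atoms: tert-butyldimethylsilyl chloride, C[Si](C)(Cl)C(C)(C)C
Why: Silylation of a hydroxyl with a silyl chloride and imidazole; the α-hydroxyl next to the lactone carbonyl is the more acidic and should react first with one equivalent at low temperature, which marks O6 for later release. No stereocentre is touched.

Step 2
Reactants: 2 (3R,4R)-3-[(tert-butyldimethylsilyl)oxy]-4-hydroxydihydrofuran-2(3H)-one
Product: 3 (3R,4R)-3-[(tert-butyldimethylsilyl)oxy]-4-methoxydihydrofuran-2(3H)-one
Conditions: Me3OBF4, 1,8-bis(dimethylamino)naphthalene, 4 Å MS, CH2Cl2, 0 °C → rt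
Reagents that add atoms: trimethyloxonium tetrafluoroborate, C[O+](C)C.F[B-](F)(F)F
Why: O-Methylation with Meerwein's salt and a non-nucleophilic proton scavenger; without alkoxide there should be no 1,2-silyl migration, no β-elimination across the lactone and no epimerisation at the α-carbon. The methyl ether placed here is the C1 methoxy group of the target.

Step 3
Reactants: 3 (3R,4R)-3-[(tert-butyldimethylsilyl)oxy]-4-methoxydihydrofuran-2(3H)-one
Product: 4 (2R,3R)-2-[(tert-butyldimethylsilyl)oxy]-4-hydroxy-N,3-dimethoxy-N-methylbutanamide
Conditions: MeNH(OMe)·HCl, AlMe3, CH2Cl2, 0 °C → rt; aq. KNaC4H4O6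
Reagents that add atoms: N,O-dimethylhydroxylamine hydrochloride, CNOC.Cl
Why: Aminolysis of a lactone by an aluminium amide (Weinreb amide formation); ring opening frees the C2 hydroxyl while the C5 carbonyl is stored at a level that one hydride later turns into the aldehyde. The aluminium alkoxide formed is a poor base, so silyl migration to the primary oxygen should not compete.

Step 4
Reactants: 4 (2R,3R)-2-[(tert-butyldimethylsilyl)oxy]-4-hydroxy-N,3-dimethoxy-N-methylbutanamide
Product: 5 (2R,3S)-2-[(tert-butyldimethylsilyl)oxy]-N,3-dimethoxy-N-methyl-4-oxobutanamide
Conditions: Dess–Martin periodinane, pyridine, CH2Cl2, 0 °C → rt; used crude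
Reagents that add atoms: none
Why: Dess–Martin oxidation of a primary alcohol under buffered, essentially neutral conditions, which should leave the α-methoxy stereocentre (C1) intact; the descriptor changes only because the priorities change.

Step 5
Reactants: 6 methyl bis(2,2,2-trifluoroethyl)phosphonoacetate; 7 (triisopropylsiloxy)methyl chloride
Product: 8 methyl 2-[bis(2,2,2-trifluoroethoxy)phosphoryl]-3-[(triisopropylsilyl)oxy]propanoate (racemic)
Conditions: NaH, THF, 0 °C; then 7, 0 °C → rt (6 in slight excess)
Reagents that add atoms: none
Why: C-Alkylation of a stabilised phosphonoacetate anion with a chloromethyl ether, a very reactive SN2 electrophile; the slight excess of 6 should suppress dialkylation.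

Step 6
Reactants: 5 (2R,3S)-2-[(tert-butyldimethylsilyl)oxy]-N,3-dimethoxy-N-methyl-4-oxobutanamide; 8 methyl 2-[bis(2,2,2-trifluoroethoxy)phosphoryl]-3-[(triisopropylsilyl)oxy]propanoate
Product: 9 methyl (2Z,4R,5R)-5-[(tert-butyldimethylsilyl)oxy]-4-methoxy-6-[methoxy(methyl)amino]-6-oxo-2-{[(triisopropylsilyl)oxy]methyl}hex-2-enoate
Conditions: 8, KN(SiMe3)2, 18-crown-6, THF, −78 °C; then 5, −78 °C
Reagents that add atoms: none
Why: Still–Gennari olefination: the bis(trifluoroethyl) phosphonate eliminates quickly from the kinetically formed adduct, which should place the ester cis to the C1 chain (2Z). The stabilised anion at −78 °C should neither epimerise C1 of 5 nor expel silanolate from C7.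

Step 7
Reactants: 9 methyl (2Z,4R,5R)-5-[(tert-butyldimethylsilyl)oxy]-4-methoxy-6-[methoxy(methyl)amino]-6-oxo-2-{[(triisopropylsilyl)oxy]methyl}hex-2-enoate
Product: 10 (2R,3R,4E)-2-[(tert-butyldimethylsilyl)oxy]-6-hydroxy-3-methoxy-5-{[(triisopropylsilyl)oxy]methyl}hex-4-enal
Conditions: i-Bu2AlH (3.5 equiv), CH2Cl2, −78 °C; MeOH quench at −78 °C, aq. KNaC4H4O6
Reagents that add atoms: none
Why: Hydride reduction with i-Bu2AlH: the N-methoxy-N-methylamide stops at the chelated hemiaminal and releases the C5 aldehyde only on work-up, while the conjugated ester is reduced to the allylic alcohol. The alkene geometry is unchanged (the descriptor becomes E only by priority).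

Step 8
Reactants: 10 (2R,3R,4E)-2-[(tert-butyldimethylsilyl)oxy]-6-hydroxy-3-methoxy-5-{[(triisopropylsilyl)oxy]methyl}hex-4-enal
Product: 11 (2Z,4R,5R)-5-[(tert-butyldimethylsilyl)oxy]-4-methoxy-2-{[(triisopropylsilyl)oxy]methyl}hex-2-enedial
Conditions: Dess–Martin periodinane, pyridine, CH2Cl2, 0 °C; short silica plug, used at once
Reagents that add atoms: none
Why: Dess–Martin oxidation of an allylic alcohol under buffered conditions, chosen because it should neither isomerise the Z alkene nor epimerise C6; the dialdehyde is not stored.

Step 9
Reactants: 11 (2Z,4R,5R)-5-[(tert-butyldimethylsilyl)oxy]-4-methoxy-2-{[(triisopropylsilyl)oxy]methyl}hex-2-enedial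
Product: 12 (1R,2R,5R,6S)-6-[(tert-butyldimethylsilyl)oxy]-5-methoxy-3-{[(triisopropylsilyl)oxy]methyl}cyclohex-3-ene-1,2-diol
Conditions: SmI2 (2.5 equiv), t-BuOH (2 equiv), THF (0.01 M), −78 °C, slow addition of 11; aq. NaHCO3/Na2S2O3
Reagents that add atoms: none
Why: Proposed new method: SmI2 (divalent samarium) should first transfer an electron to the conjugated C4 aldehyde, the more easily reduced carbonyl, to give a samarium-bound allylic ketyl; its carbonyl carbon C4 then attacks the samarium-activated C5 aldehyde and a second electron gives a cyclic samarium diolate that is protonated on work-up, the closest known reaction type being the SmI2 pinacol cyclisation of carbohydrate-derived 1,6-dialdehydes to cis-cyclohexane-1,2-diols. The ring closes in a 6-exo-trig mode onto the C5 carbonyl, which is possible because the Z C2=C3 bond holds C4 and C5 within bonding distance. Coupling through the ketyl β-carbon C2 is excluded because it would close a cyclobutane. C5 should be set by the C6 stereocentre: the new C5–O bond takes the side opposite the C6 silyloxy group to avoid steric and dipolar repulsion in the α-oxygenated aldehyde. C4 should be set by samarium bridging of the two oxygens in the coupling transition state, which places O4 cis to O5. The step needs carbonyl–carbonyl coupling to win over simple reduction of the enal, over loss of the C1 methoxy group from a dienolate, over rotation about C2–C3 in the allylic ketyl and over intermolecular coupling at C2. Low temperature, the absence of strongly donating additives, high dilution and slow addition of 11 are meant to secure this, and the bulky triisopropylsilyl ether at O7 should resist silyl transfer to the C4 alkoxide.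

Step 10
Reactants: 12 (1R,2R,5R,6S)-6-[(tert-butyldimethylsilyl)oxy]-5-methoxy-3-{[(triisopropylsilyl)oxy]methyl}cyclohex-3-ene-1,2-diol; 13 benzoyl chloride
Product: 15 (1R,2R,5R,6R)-6-[(tert-butyldimethylsilyl)oxy]-2-hydroxy-5-methoxy-3-{[(triisopropylsilyl)oxy]methyl}cyclohex-3-en-1-yl benzoate, via stannylene acetal 14 (not isolated)
Conditions: Bu2SnO, toluene, reflux (Dean–Stark); then BzCl (13, 1.05 equiv), 0 °C → rt
Reagents that add atoms: dibutyltin oxide, CCCC[Sn](=O)CCCC (tin is carried only by intermediate 14)
Why: Regioselective acylation through a dibutylstannylene acetal, which in cyclic cis-diols reacts at the equatorial oxygen. In 12, O5 and O6 should sit trans-diequatorial while O4 is pseudoaxial (this avoids allylic strain with the C3 substituent), and O4 is further shielded by the triisopropylsilyloxymethyl group, so the benzoate should go to O5. No stereocentre is formed.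

Step 11
Reactants: 15 (1R,2R,5R,6R)-6-[(tert-butyldimethylsilyl)oxy]-2-hydroxy-5-methoxy-3-{[(triisopropylsilyl)oxy]methyl}cyclohex-3-en-1-yl benzoate
Product: 16 (1R,2R,5R,6R)-2,6-dihydroxy-3-(hydroxymethyl)-5-methoxycyclohex-3-en-1-yl benzoate
Conditions: HF·pyridine, pyridine, THF, 0 °C → rt
Reagents that add atoms: none
Why: Fluoride cleavage of both silyl ethers with buffered HF·pyridine; the mildly acidic medium should not promote 1,2-migration of the C5 benzoate or ionisation of the allylic ether.

Step 12
Reactants: 16 (1R,2R,5R,6R)-2,6-dihydroxy-3-(hydroxymethyl)-5-methoxycyclohex-3-en-1-yl benzoate; 13 benzoyl chloride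
Product: 17 [(3R,4R,5R,6R)-5-(benzoyloxy)-4,6-dihydroxy-3-methoxycyclohex-1-en-1-yl]methyl benzoate (CNP0349013.4)
Conditions: BzCl (13, 1.05 equiv), 2,4,6-collidine, CH2Cl2, −40 °C
Reagents that add atoms: none
Why: Chemoselective acylation of a primary allylic alcohol in the presence of two secondary ones, under kinetic control at low temperature with a hindered pyridine base that should not induce acyl migration. This completes the target.

## Compound list

1 | D-erythronolactone, (3R,4R)-3,4-dihydroxydihydrofuran-2(3H)-one | O=C1[C@H](O)[C@H](O)CO1 | starting material
2 | (3R,4R)-3-[(tert-butyldimethylsilyl)oxy]-4-hydroxydihydrofuran-2(3H)-one | O=C1[C@H](O[Si](C)(C)C(C)(C)C)[C@H](O)CO1 | intermediate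
3 | (3R,4R)-3-[(tert-butyldimethylsilyl)oxy]-4-methoxydihydrofuran-2(3H)-one | O=C1[C@H](O[Si](C)(C)C(C)(C)C)[C@H](OC)CO1 | intermediate
4 | (2R,3R)-2-[(tert-butyldimethylsilyl)oxy]-4-hydroxy-N,3-dimethoxy-N-methylbutanamide | CON(C)C(=O)[C@H](O[Si](C)(C)C(C)(C)C)[C@H](OC)CO | intermediate
5 | (2R,3S)-2-[(tert-butyldimethylsilyl)oxy]-N,3-dimethoxy-N-methyl-4-oxobutanamide | CON(C)C(=O)[C@H](O[Si](C)(C)C(C)(C)C)[C@H](OC)C=O | intermediate
6 | methyl bis(2,2,2-trifluoroethyl)phosphonoacetate | COC(=O)CP(=O)(OCC(F)(F)F)OCC(F)(F)F | starting material
7 | (triisopropylsiloxy)methyl chloride | ClCO[Si](C(C)C)(C(C)C)C(C)C | starting material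
8 | methyl 2-[bis(2,2,2-trifluoroethoxy)phosphoryl]-3-[(triisopropylsilyl)oxy]propanoate (racemic) | COC(=O)C(CO[Si](C(C)C)(C(C)C)C(C)C)P(=O)(OCC(F)(F)F)OCC(F)(F)F | intermediate
9 | methyl (2Z,4R,5R)-5-[(tert-butyldimethylsilyl)oxy]-4-methoxy-6-[methoxy(methyl)amino]-6-oxo-2-{[(triisopropylsilyl)oxy]methyl}hex-2-enoate | CON(C)C(=O)[C@H](O[Si](C)(C)C(C)(C)C)[C@H](OC)/C=C(\C(=O)OC)CO[Si](C(C)C)(C(C)C)C(C)C | intermediate
10 | (2R,3R,4E)-2-[(tert-butyldimethylsilyl)oxy]-6-hydroxy-3-methoxy-5-{[(triisopropylsilyl)oxy]methyl}hex-4-enal (CH2OH cis to the C3 chain) | O=C[C@H](O[Si](C)(C)C(C)(C)C)[C@H](OC)/C=C(\CO)CO[Si](C(C)C)(C(C)C)C(C)C | intermediate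
11 | (2Z,4R,5R)-5-[(tert-butyldimethylsilyl)oxy]-4-methoxy-2-{[(triisopropylsilyl)oxy]methyl}hex-2-enedial | O=C/C(CO[Si](C(C)C)(C(C)C)C(C)C)=C\[C@@H](OC)[C@@H](O[Si](C)(C)C(C)(C)C)C=O | intermediate
12 | (1R,2R,5R,6S)-6-[(tert-butyldimethylsilyl)oxy]-5-methoxy-3-{[(triisopropylsilyl)oxy]methyl}cyclohex-3-ene-1,2-diol (O4/O5 cis, O5/O6 trans, O6/O1 cis in target numbering) | CO[C@@H]1C=C(CO[Si](C(C)C)(C(C)C)C(C)C)[C@@H](O)[C@@H](O)[C@@H]1O[Si](C)(C)C(C)(C)C | intermediate
13 | benzoyl chloride | O=C(Cl)c1ccccc1 | starting material
14 | 4,5-O-dibutylstannylene acetal of 12 (2,2-dibutyl-1,3,2-dioxastannolane fused cis at C4/C5, other groups as in 12) | CO[C@@H]1C=C(CO[Si](C(C)C)(C(C)C)C(C)C)[C@@H](O[Sn]2(CCCC)CCCC)[C@@H](O2)[C@@H]1O[Si](C)(C)C(C)(C)C | intermediate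
15 | (1R,2R,5R,6R)-6-[(tert-butyldimethylsilyl)oxy]-2-hydroxy-5-methoxy-3-{[(triisopropylsilyl)oxy]methyl}cyclohex-3-en-1-yl benzoate | CO[C@@H]1C=C(CO[Si](C(C)C)(C(C)C)C(C)C)[C@@H](O)[C@@H](OC(=O)c2ccccc2)[C@@H]1O[Si](C)(C)C(C)(C)C | intermediate
16 | (1R,2R,5R,6R)-2,6-dihydroxy-3-(hydroxymethyl)-5-methoxycyclohex-3-en-1-yl benzoate | CO[C@@H]1C=C(CO)[C@@H](O)[C@@H](OC(=O)c2ccccc2)[C@@H]1O | intermediate
17 | [(3R,4R,5R,6R)-5-(benzoyloxy)-4,6-dihydroxy-3-methoxycyclohex-1-en-1-yl]methyl benzoate (CNP0349013.4) | CO[C@@H]1C=C(COC(=O)c2ccccc2)[C@@H](O)[C@@H](OC(=O)c2ccccc2)[C@@H]1O | target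

## Step count and least certain steps

Total step count: 12. Longest linear sequence: 11 steps (1 → 17 through steps 1–4 and 6–12); step 5 prepares the phosphonate 8 on a side branch.

Step 9 (key step, the one carrying the label). The most likely failure is reduction without coupling. The enal may take up two electrons to give the allylic alcohol, or a dienolate that expels the C1 methoxy group. The allylic ketyl may rotate about C2–C3 and lose the Z geometry that closure needs. Coupling may occur between two molecules at C2. All of these compete because an enal ketyl is a stabilised, long-lived intermediate. The fallback uses known reactions only. It sets out from 11: both aldehydes are methylenated under non-basic conditions (Zn, CH2I2, TiCl4, THF) to give the triene F1. Ring-closing metathesis with the second-generation Grubbs catalyst joins the two terminal vinyl groups, with loss of ethene, to give the cyclohexa-1,3-diene F2. Osmium-catalysed cis-dihydroxylation (OsO4 cat., N-methylmorpholine N-oxide, acetone/water) of the disubstituted C4=C5 bond, on the face opposite the C6 silyloxy group, should then give 12, where the route is rejoined. The ring is thus closed as a C4=C5 alkene and the diol is set afterwards by a reagent that adds both oxygens to one face. Its own weak point would be the choice between the two alkenes of F2.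

Step 10. The most likely failure is acylation at O4, or poor discrimination between O4 and O5, if the ring does not adopt the half-chair with O5 equatorial or if the allylic oxygen of the tin acetal proves the more nucleophilic. The fallback sets out from 12: trimethyl orthobenzoate with catalytic camphorsulfonic acid would give the cyclic orthobenzoate F3, and mild aqueous acetic acid would open it to the monobenzoate. Orthoester opening leaves the ester on the axial oxygen, whereas the tin acetal acylates the equatorial one. The two methods therefore have opposite preferences, and the orthoester route should deliver the O5 benzoate in the case where the tin route fails for conformational reasons. It rejoins the route at 15.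

Step 6. The most likely failures are erosion of the Z selectivity with the α-branched phosphonate, expulsion of silanolate from the phosphonate anion (retro-oxa-Michael), and epimerisation of the α-methoxy aldehyde by the base. The fallback sets out from 6 and 5. Compound 6 is brominated (NaH, then Br2, THF) to the α-bromo phosphonate F4. Olefination of 5 with F4 under the same potassium/crown conditions should give the (E)-α-bromo enoate F5, in which the ester is again cis to the C1 chain. Stille coupling of F5 with (tributylstannyl)methanol (Pd(PPh3)4, zerovalent palladium, dioxane, 80 °C) should give the hydroxymethyl enoate F6 with retention of geometry. Silylation with triisopropylsilyl triflate and 2,6-lutidine then returns to the route at 9.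

Step 7. The most likely failure is cyclisation of the freshly released hydroxy aldehyde to a seven-membered lactol, which step 8 would over-oxidise to a lactone, together with partial over-reduction of the aldehyde during the quench. The fallback sets out from 9: after the i-Bu2AlH reduction, NaBH4 in methanol is added to the crude mixture, so that both termini end as alcohols in the diol F7. A Swern oxidation, which activates both hydroxyls before any base is added, then converts F7 directly into 11, where the route is rejoined. The hydroxy aldehyde is never handled in this variant.

## Further compounds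

F1 | step 9 | (3S,4R,5E)-3-[(tert-butyldimethylsilyl)oxy]-4-methoxy-6-{[(triisopropylsilyl)oxy]methyl}octa-1,5,7-triene | C=C/C(CO[Si](C(C)C)(C(C)C)C(C)C)=C\[C@@H](OC)[C@@H](O[Si](C)(C)C(C)(C)C)C=C
F2 | step 9 | (5S,6R)-5-[(tert-butyldimethylsilyl)oxy]-6-methoxy-2-{[(triisopropylsilyl)oxy]methyl}cyclohexa-1,3-diene | CO[C@@H]1C=C(CO[Si](C(C)C)(C(C)C)C(C)C)C=C[C@@H]1O[Si](C)(C)C(C)(C)C
F3 | step 10 | cyclic orthobenzoate of 12 (2-methoxy-2-phenyl-1,3-dioxolane spanning O4 and O5, mixture at the orthoester carbon) | CO[C@@H]1C=C(CO[Si](C(C)C)(C(C)C)C(C)C)[C@@H](OC2(OC)c3ccccc3)[C@@H](O2)[C@@H]1O[Si](C)(C)C(C)(C)C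
F4 | step 6 | methyl 2-[bis(2,2,2-trifluoroethoxy)phosphoryl]-2-bromoacetate (racemic) | COC(=O)C(Br)P(=O)(OCC(F)(F)F)OCC(F)(F)F
F5 | step 6 | methyl (2E,4R,5R)-2-bromo-5-[(tert-butyldimethylsilyl)oxy]-4-methoxy-6-[methoxy(methyl)amino]-6-oxohex-2-enoate | CON(C)C(=O)[C@H](O[Si](C)(C)C(C)(C)C)[C@H](OC)/C=C(\C(=O)OC)Br
F6 | step 6 | methyl (2Z,4R,5R)-5-[(tert-butyldimethylsilyl)oxy]-2-(hydroxymethyl)-4-methoxy-6-[methoxy(methyl)amino]-6-oxohex-2-enoate | CON(C)C(=O)[C@H](O[Si](C)(C)C(C)(C)C)[C@H](OC)/C=C(\C(=O)OC)CO
F7 | step 7 | (2S,3R,4E)-2-[(tert-butyldimethylsilyl)oxy]-3-methoxy-5-{[(triisopropylsilyl)oxy]methyl}hex-4-ene-1,6-diol | OC[C@H](O[Si](C)(C)C(C)(C)C)[C@H](OC)/C=C(\CO)CO[Si](C(C)C)(C(C)C)C(C)C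
A1 | alternative 1 | bromobenzene | Brc1ccccc1
A2 | alternative 1 | (1S,2S)-3-bromocyclohexa-3,5-diene-1,2-diol | BrC1=CC=C[C@H](O)[C@@H]1O
A3 | alternative 2 | methyl 2-oxo-2H-pyran-3-carboxylate | COC(=O)C1=CC=COC1=O
A4 | alternative 2 | 2,2-dimethyl-1,3-dioxole | CC1(C)OC=CO1
A5 | alternative 2 | methyl 7,8-(isopropylidenedioxy)-3-oxo-2-oxabicyclo[2.2.2]oct-5-ene-4-carboxylate (endo adduct) | O=C1O[C@@H]2C=C[C@@]1(C(=O)OC)[C@H]3OC(C)(C)O[C@@H]23
A6 | alternative 3 | 2-[(tert-butyldimethylsilyloxy)methyl]-4,4-dimethoxycyclohexa-2,5-dien-1-one | COC1(OC)C=CC(=O)C(CO[Si](C)(C)C(C)(C)C)=C1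
A7 | alternative 3 | 5,6-epoxy-2-[(tert-butyldimethylsilyloxy)methyl]-4,4-dimethoxycyclohex-2-en-1-one | COC1(OC)C=C(CO[Si](C)(C)C(C)(C)C)C(=O)[C@@H]2O[C@H]12
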